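The runs stem from a simulated flask from invented constants; scatter was added.

| setting | dusk | dawn | flask |
|---|---|---|---|
| starting material | 0.020 M | 0.020 M | 0.020 M |
| second substrate | 0.020 M | 0.020 M | 0.0200 M |
| gas | 2.4 mM (held) | 2.4 mM (held) | 2.4 mM (held) |
| capture agent | 0.020 M | 0.020 M | 0.0200 M |
| free catalyst | 2 mM | 2 mM | 2.0 mM |
| temperature | 25 °C | 20 °C | 25 °C |
| remark | the very flask that is asked about, followed so far | run made earlier |  |
| time |  |  | 2.0 d |

| run | time / h | target / % | starting material / % |
|---|---|---|---|
| dusk | 2.50 | 37.5 | 63.0 |
| dusk | 4.00 | 37.8 | 60.3 |
| dusk | 5.00 | 39.1 | 61.8 |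
| dusk | 8.00 | 39.7 | 61.1 |
| dusk | 12.0 | 40.2 | 59.9 |
| dusk | 20.0 | 38.6 | 62.5 |
| dusk | 30.0 | 39.1 | 61.3 |
| dawn | 2.50 | 44.3 | 56.0 |
| dawn | 4.00 | 47.1 | 50.7 |
| dawn | 5.00 | 50.7 | 48.7 |
| dawn | 8.00 | 52.4 | 49.8 |
| dawn | 12.0 | 51.3 | 47.4 |
| dawn | 20.0 | 51.5 | 48.6 |
| dawn | 30.0 | 52.1 | 48.6 |

(readings scatter by 1 percentage point)

- south: change nothing and wait 15 h more
- north-east: at 2.0 d take out 90% of the target then present, then wait 15 h
- north: at 2.0 d add free catalyst, 100% of the amount charged, then wait 15 h
- north-west: at 2.0 d raise the temperature by 20 K, then wait 15 h

- target taken out counts as made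
- at the start none of the gas is in solution
- additions bring no volume worth counting

1. target, in percent of the starting material first charged, at 2.0 d
2. what to do for the largest gain in target; "none" if nothing gains more than 2 percentage points (south / north-east / north / north-west / none)
3. target present, with what was taken out counted in, in percent of the starting material first charged, after south
4. target present, with what was taken out counted in, in percent of the starting material first charged, after north-west

The thing to watch in the dusk flask, which is the asked flask followed so far, is the leftover. The target readings from 5.00 h on average 39.3%, so a fraction 60.7% of the starting material stays unused. The first reading, at 2.50 h, already stands at 95.3% of that level. The curve has thus risen on average by 0.150 h⁻¹ of the charge, and a line of that slope meets the level at 2.62 h, so the knee lies about there or earlier. After it the target runs flat, lower than the starting material. In the colder dawn run the target passes the starting material between 4.00 h and 5.00 h and levels at 51.6%.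

The readings do not separate an equilibrium from a dying catalyst, but this reckoning commits to the dying catalyst: each catalyst charged gives about 3.93 targets and is then lost, taking one second substrate with it. The second substrate then ends at 90.0% of its charge. Call 4.74 the selectivity factor, the logarithm of the fraction of starting material left over the logarithm of the fraction of second substrate left. Starting material falls that many times faster, relative to what is present, than second substrate.

On this reading nothing turns over after the knee, and 2.0 d lies far beyond it. The target therefore stays at 39.3% at the asked time, after south, after north-east and after north-west. Fresh catalyst takes the second substrate to 80.0%, so the starting material falls to 34.7%. That gains 26 percentage points, more than the margin, so the choice here is north.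

The forecast, holding that “A plateau that falls on warming fits an exothermic equilibrium”, gave 39.1% (38.2% to 40%), north-east as the best move, 39.1% after south and 9% after north-west.

The flask gives 38.9%, 38.9% after south and 38.9% after north-west. Its best move is north, which brings 26 points, while north-east brings 0 points.

    starting material + free catalyst ⇌ catalyst intermediate A (K = 220 M⁻¹, k = 1.00 M⁻¹ s⁻¹, Ea = 42.0 kJ mol⁻¹, ΔH = −60.0 kJ mol⁻¹)
    partner + catalyst intermediate A → free catalyst + target (k = 0.740 M⁻¹ s⁻¹, Ea = 35.0 kJ mol⁻¹)
    second substrate + free catalyst ⇌ catalyst intermediate B (K = 32.0 M⁻¹, k = 0.0630 M⁻¹ s⁻¹, Ea = 50.0 kJ mol⁻¹, ΔH = 15.0 kJ mol⁻¹)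
    partner + catalyst intermediate B → free catalyst + second product (k = 0.480 M⁻¹ s⁻¹, Ea = 48.0 kJ mol⁻¹)
    gas ⇌ partner, rate k5*(csat - [partner]) (kL = 0.0220 s⁻¹)
    catalyst intermediate B + capture agent → trapped intermediate (k = 1.60 M⁻¹ s⁻¹, Ea = 51.0 kJ mol⁻¹)
    partner → decomposed reagent (k = 2.40 × 10⁻⁵ s⁻¹, Ea = 91.0 kJ mol⁻¹)
    (constants at 25 °C)

At 48.0 h the flask holds free catalyst at 0% and trapped intermediate at 100% of the catalyst charged, with second substrate at 90% of its charge. The neighbouring flask is charged with 0.012 M of second substrate and nothing else changed. With the factor held at 4.74, its second substrate should end at 83.3%, its starting material at 42.1% and its target at 57.9%. That neighbour ends with second substrate at 83%, starting material at 43% and target at 57.4%.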